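**Plan**

- Ring A bears oxygen on every carbon except C4a. O6 and O8a lie para to each other with the methoxy carbons C7 and C8 between them, which is the hydroquinone that a dimethyl squarate core gives on thermal ring expansion.
- Retrosynthesis: first the O5-ethyl and the O6/O2' benzyl groups are removed. Ring C is then cut at O1–C2 and C2–C3 (chalcone from the ring B aldehyde) and at C4–C4a (C-acetylation). Ring A is cut at C4a–C8a (six-electron electrocyclisation) and at C5–C6 (vinyllithium addition to the squarate).
- Forward: squarate → cyclobutenone → ring A hydroquinone → acetophenone → selective O6 benzylation → Claisen–Schmidt condensation with the ring B aldehyde → ring C by oxidative cyclisation → one-pot dealkylation.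
- Stereochemistry: the target has no stereocentre. The carbinol carbon of the cyclobutenone and C2 of the transient flavanone are racemic and both become sp2; the chalcone is E by thermodynamic control.

Key step: step 2

**Route**

Step 1
Reactants: 1 dimethyl squarate (3,4-dimethoxycyclobut-3-ene-1,2-dione); 2 ethyl vinyl ether
Product: 4 racemic 4-(1-ethoxyethenyl)-4-hydroxy-2,3-dimethoxycyclobut-2-en-1-one, via 1-ethoxyvinyllithium 3 (not isolated)
Conditions: 2, t-BuLi, THF, −78 → 0 °C; then 1, THF, −78 °C; aq. NH4Cl at −78 °C; Et3N-deactivated silica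
Reagents that add atoms: none
Why: α-Lithiation of the vinyl ether gives an acyl-anion equivalent that should add once, in the 1,2 sense, to one of the two equivalent squarate carbonyls at low temperature (organolithium 1,2-addition), the alkoxide formed deactivating the remaining vinylogous ester carbonyl; the new carbinol centre arises as a racemate, which does not matter because it is planarised in step 2.

Step 2
Reactants: 4 racemic 4-(1-ethoxyethenyl)-4-hydroxy-2,3-dimethoxycyclobut-2-en-1-one
Product: 7 5-ethoxy-2,3-dimethoxybenzene-1,4-diol, via dienylketene 5 (not isolated), via cyclohexadienone tautomer 6 (not isolated)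
Conditions: degassed toluene, 110 °C, Ar, base-washed glassware; concentrated under Ar and used directly
Reagents that add atoms: none
Why: Heating should open the cyclobutenone by conrotatory four-electron cleavage of the C1–C4 bond to the (Z)-dienylketene 5; a disrotatory six-electron electrocyclisation then joins the ketene carbon (future C8a) to the terminal CH2 of the enol ether (future C4a), and the dienone 6 enolises to the aromatic hydroquinone 7. The closest known reaction type is the thermal ring expansion of squarate-derived 4-alkenyl-4-hydroxycyclobutenones to hydroquinones (Moore-type benzannulation). The one ring closed is the six-membered carbocycle of ring A, formed by 6π electrocyclic closure of a triene whose ketene C=C is one terminus. No stereocentre is created, and the racemic carbinol carbon of 4 becomes an sp2 carbon. The step needs torquoselectivity in the ring opening: the electron-donating hydroxyl at C4 rotates outward, which turns the ethoxyvinyl group inward next to the ketene, so carbocyclisation should win over lactonisation to a furanone. Regiochemistry needs no control, because every carbon of the new ring already carries its oxygen and the only CH is the former vinyl terminus.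

Step 3
Reactants: 7 5-ethoxy-2,3-dimethoxybenzene-1,4-diol
Product: 9 1-(2-ethoxy-3,6-dihydroxy-4,5-dimethoxyphenyl)ethan-1-one, via difluoroboron chelate 8 (not isolated)
Conditions: AcOH, BF3·OEt2, 80 °C, Ar; then aq. MeOH, HCl, 60 °C
Reagents that add atoms: acetic acid, CC(=O)O
Why: Friedel–Crafts C-acetylation of a polyoxygenated phenol with acetic acid and BF3 (the direct form of the Fries process) should occur at the only unsubstituted ring carbon, which is ortho to a hydroxyl, ortho to the ethoxy group and para to a methoxy group, and is driven by the six-membered O–BF2–O chelate that the work-up hydrolyses.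

Step 4
Reactants: 9 1-(2-ethoxy-3,6-dihydroxy-4,5-dimethoxyphenyl)ethan-1-one
Product: 10 1-[3-(benzyloxy)-2-ethoxy-6-hydroxy-4,5-dimethoxyphenyl]ethan-1-one
Conditions: BnBr (1.05 equiv), K2CO3, acetone, reflux, Ar
Reagents that add atoms: benzyl bromide, BrCc1ccccc1
Why: Williamson etherification should select the C3 hydroxyl, because the C6 hydroxyl is hydrogen-bonded to the acetyl carbonyl and its phenoxide is a poor nucleophile, the usual pattern for 2,5-dihydroxyacetophenones.

Step 5
Reactants: 11 2-hydroxy-6-methoxybenzaldehyde
Product: 12 2-(benzyloxy)-6-methoxybenzaldehyde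
Conditions: BnBr, K2CO3, DMF, 60 °C
Reagents that add atoms: benzyl bromide, BrCc1ccccc1
Why: Williamson etherification of a salicylaldehyde phenol under carbonate conditions is routine and masks the future 2'-hydroxyl against the base of step 6 and the iodine of step 7.

Step 6
Reactants: 10 1-[3-(benzyloxy)-2-ethoxy-6-hydroxy-4,5-dimethoxyphenyl]ethan-1-one; 12 2-(benzyloxy)-6-methoxybenzaldehyde
Product: 13 (2E)-1-[3-(benzyloxy)-2-ethoxy-6-hydroxy-4,5-dimethoxyphenyl]-3-[2-(benzyloxy)-6-methoxyphenyl]prop-2-en-1-one
Conditions: KOH, EtOH, rt; then dilute HCl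
Reagents that add atoms: none
Why: Claisen–Schmidt condensation (crossed aldol with E1cB dehydration) between the methyl ketone and the non-enolisable aldehyde should give the thermodynamically favoured E-enone, as is standard for fully oxygenated 2'-hydroxyacetophenones.

Step 7
Reactants: 13 (2E)-1-[3-(benzyloxy)-2-ethoxy-6-hydroxy-4,5-dimethoxyphenyl]-3-[2-(benzyloxy)-6-methoxyphenyl]prop-2-en-1-one
Product: 15 6-(benzyloxy)-2-[2-(benzyloxy)-6-methoxyphenyl]-5-ethoxy-7,8-dimethoxy-4H-chromen-4-one, via flavanone 14 (not isolated)
Conditions: I2 (10 mol %), DMSO, 130 °C; aq. Na2S2O3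
Reagents that add atoms: none
Why: Iodine-catalysed oxidative cyclisation of a 2'-hydroxychalcone: 6-endo-trig oxa-Michael addition of the free phenol (future O1) to the enone gives the flavanone, whose α-iodination and loss of HI should aromatise ring C while DMSO reoxidises HI to iodine; since the other phenol is benzylated, only one oxygen can close the ring.

Step 8
Reactants: 15 6-(benzyloxy)-2-[2-(benzyloxy)-6-methoxyphenyl]-5-ethoxy-7,8-dimethoxy-4H-chromen-4-one
Product: 16 5,6-dihydroxy-2-(2-hydroxy-6-methoxyphenyl)-7,8-dimethoxy-4H-chromen-4-one (5,6,2'-trihydroxy-7,8,6'-trimethoxyflavone)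
Conditions: BCl3 (excess), C6HMe5, CH2Cl2, −78 °C → rt; MeOH, then H2O
Reagents that add atoms: none
Why: Lewis-acid ether cleavage: BCl3 with pentamethylbenzene as benzyl cation scavenger should remove both benzyl ethers at low temperature, and on warming the boron chelated between the C4 carbonyl and O5 activates only the ethyl group for chloride attack, so the non-chelated methyl ethers at C7, C8 and C6' should remain.

**Compound list**

1 | dimethyl squarate (3,4-dimethoxycyclobut-3-ene-1,2-dione) | COC1=C(OC)C(=O)C1=O | starting material
2 | ethyl vinyl ether (ethoxyethene) | C=COCC | starting material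
3 | 1-ethoxyvinyllithium (formed in the flask, not isolated) | [Li]C(=C)OCC | intermediate
4 | racemic 4-(1-ethoxyethenyl)-4-hydroxy-2,3-dimethoxycyclobut-2-en-1-one | COC1=C(OC)C(O)(C(=C)OCC)C1=O | intermediate
5 | (3Z)-5-ethoxy-4-hydroxy-2,3-dimethoxyhexa-1,3,5-trien-1-one, the dienylketene (not isolated) | O=C=C(OC)/C(OC)=C(O)\C(=C)OCC | intermediate
6 | 5-ethoxy-4-hydroxy-2,3-dimethoxycyclohexa-2,4-dien-1-one (not isolated) | CCOC1=C(O)C(OC)=C(OC)C(=O)C1 | intermediate
7 | 5-ethoxy-2,3-dimethoxybenzene-1,4-diol | CCOc1cc(O)c(OC)c(OC)c1O | intermediate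
8 | difluoroboron chelate of 9, boron bridging the C6 phenol oxygen and the ketone oxygen (not isolated) | CC1=[O+][B-](F)(F)Oc2c1c(OCC)c(O)c(OC)c2OC | intermediate
9 | 1-(2-ethoxy-3,6-dihydroxy-4,5-dimethoxyphenyl)ethan-1-one | CC(=O)c1c(OCC)c(O)c(OC)c(OC)c1O | intermediate
10 | 1-[3-(benzyloxy)-2-ethoxy-6-hydroxy-4,5-dimethoxyphenyl]ethan-1-one | CC(=O)c1c(OCC)c(OCc2ccccc2)c(OC)c(OC)c1O | intermediate
11 | 2-hydroxy-6-methoxybenzaldehyde | COc1cccc(O)c1C=O | starting material
12 | 2-(benzyloxy)-6-methoxybenzaldehyde | COc1cccc(OCc2ccccc2)c1C=O | intermediate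
13 | (2E)-1-[3-(benzyloxy)-2-ethoxy-6-hydroxy-4,5-dimethoxyphenyl]-3-[2-(benzyloxy)-6-methoxyphenyl]prop-2-en-1-one | CCOc1c(OCc2ccccc2)c(OC)c(OC)c(O)c1C(=O)/C=C/c1c(OC)cccc1OCc1ccccc1 | intermediate
14 | racemic 6-(benzyloxy)-2-[2-(benzyloxy)-6-methoxyphenyl]-5-ethoxy-7,8-dimethoxy-2,3-dihydro-4H-chromen-4-one, the flavanone (not isolated) | CCOc1c(OCc2ccccc2)c(OC)c(OC)c2OC(CC(=O)c12)c1c(OC)cccc1OCc1ccccc1 | intermediate
15 | 6-(benzyloxy)-2-[2-(benzyloxy)-6-methoxyphenyl]-5-ethoxy-7,8-dimethoxy-4H-chromen-4-one | CCOc1c(OCc2ccccc2)c(OC)c(OC)c2oc(-c3c(OC)cccc3OCc3ccccc3)cc(=O)c12 | intermediate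
16 | 5,6-dihydroxy-2-(2-hydroxy-6-methoxyphenyl)-7,8-dimethoxy-4H-chromen-4-one | COc1cccc(O)c1-c1cc(=O)c2c(O)c(O)c(OC)c(OC)c2o1 | target

**Count**

Total steps: 8. Longest linear sequence: 7 steps (1, 2, 3, 4, 6, 7, 8, from dimethyl squarate); step 5 is a one-step side branch.

**Steps most likely to fail**

Step 2. Three processes threaten it: the free hydroxyl may capture the ketene (lactonisation to a furanone) if rotation is not fully outward; the enol ether may be hydrolysed by trace acid before ring opening; and the electron-rich hydroquinone may be oxidised by air during isolation. The fallback keeps the same ring opening and closure but caps the hydroxyl. It sets out from 4, which is silylated (Me3SiCl, Et3N, CH2Cl2, 0 °C) to 4-(1-ethoxyethenyl)-2,3-dimethoxy-4-[(trimethylsilyl)oxy]cyclobut-2-en-1-one F1. Thermolysis of this ether in toluene at 110 °C should give the air-stable mono-silyl ether 5-ethoxy-2,3-dimethoxy-4-[(trimethylsilyl)oxy]phenol F2, since the oxygen can no longer add to the ketene. Methanolysis (citric acid, MeOH, Ar) then comes back to the route at 7.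

Step 3. O-acylation may outrun C-acylation, the hydroquinone may be oxidised to the quinone, or the Lewis acid may dealkylate the ring at 80 °C. The fallback sets out from 7 and uses a Houben–Hoesch reaction (MeCN, ZnCl2, HCl gas, Et2O, 0 °C), which works below room temperature and cannot O-acylate. It should give the ketiminium salt 1-(2-ethoxy-3,6-dihydroxy-4,5-dimethoxyphenyl)ethan-1-iminium chloride F3, and hydrolysis in hot water comes back to the route at 9.

Step 8. De-ethylation at O5 may be incomplete, the C7 methyl ether may be lost once O6 carries boron, or ring B may be C-benzylated by escaping benzyl cation. The fallback separates the two kinds of cleavage. It sets out from 15: hydrogenolysis (H2, Pd/C, EtOAc–MeOH, rt) should remove both benzyl groups to give 5-ethoxy-6-hydroxy-2-(2-hydroxy-6-methoxyphenyl)-7,8-dimethoxy-4H-chromen-4-one F4. Chelation-controlled de-ethylation with AlCl3 in MeCN at 50 °C, followed by aq. HCl, then comes back to the route at 16.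

**Further compounds**

F1 | step 2 | racemic 4-(1-ethoxyethenyl)-2,3-dimethoxy-4-[(trimethylsilyl)oxy]cyclobut-2-en-1-one | COC1=C(OC)C(O[Si](C)(C)C)(C(=C)OCC)C1=O
F2 | step 2 | 5-ethoxy-2,3-dimethoxy-4-[(trimethylsilyl)oxy]phenol | CCOc1cc(O)c(OC)c(OC)c1O[Si](C)(C)C
F3 | step 3 | 1-(2-ethoxy-3,6-dihydroxy-4,5-dimethoxyphenyl)ethan-1-iminium chloride | CC(=[NH2+])c1c(OCC)c(O)c(OC)c(OC)c1O.[Cl-]
F4 | step 8 | 5-ethoxy-6-hydroxy-2-(2-hydroxy-6-methoxyphenyl)-7,8-dimethoxy-4H-chromen-4-one | CCOc1c(O)c(OC)c(OC)c2oc(-c3c(OC)cccc3O)cc(=O)c12
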